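The route rests on disconnecting C1–C10, the bond joining the oxolane carbon C1 (bearing the ring oxygen) to the tertiary carbinol C10. A samarium Barbier cyclisation of an anomeric 2-pyridyl sulfone onto a methyl ketone closes the ten-membered carbocycle, and with it the 11-oxabicyclo[6.2.1]undecane core, in one operation, setting C1 and C10. It exploits the 1,2-dioxygenated C1–C10 unit and the cis-2,5-bridged oxolane. The precursor is an open chain: a (R)-linalool-derived sulfonyl oxolane (C1–C5, C15) linked by a C5–C6 aldol to a butenolide bearing the β-silyloxy ketone side chain; the C5=C6 alkene is formed after ring closure.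

Key step: step 11

Remark on numbering: germacrane numbering is used throughout. C1–C4 and the bridging oxygen form the oxolane (C1 is the CH, C4 the quaternary carbon with methyl C15). C5=C6 is the exocyclic enol-lactone alkene. C6, C7, C11 and C12 form the butenolide (C12 carbonyl, C13 the CH2O group on C11). C8 carries the methacrylate, C9 is the CH2, C10 the tertiary carbinol with methyl C14.

Remark on mixtures: compounds 4–6 are carried as both epimers at the sulfonyl-bearing carbon, and 19–23 also as mixtures at C5 and C6. These centres are erased in steps 11 and 12. TBS = tert-butyldimethylsilyl.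

Step 1
Reactants: 1 (R)-(−)-linalool
Product: 3 (5R)-5-ethenyl-5-methyloxolan-2-ol (lactol; both anomers), via secondary ozonide 2 (not isolated)
Conditions: O3 (1 equiv, Sudan Red 7B end-point), CH2Cl2, −78 °C; then Me2S, −78 °C → rt
Reagents that add atoms: ozone, [O-][O+]=O
Why: Ozonolysis with reductive work-up cleaves the electron-rich trisubstituted alkene well before the vinyl group, and the freed γ-hydroxy aldehyde closes to the lactol, so the linalool stereocentre becomes C4 (R) untouched.

Step 2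
Reactants: 3 (5R)-5-ethenyl-5-methyloxolan-2-ol
Product: 4 2-{[(5R)-5-ethenyl-5-methyloxolan-2-yl]sulfonyl}pyridine (both C2 epimers)
Conditions: sodium pyridine-2-sulfinate (1.5 equiv), CF3CO2H (1.5 equiv), CaCl2, CH2Cl2, 0 °C → rt
Reagents that add atoms: sodium pyridine-2-sulfinate, [Na+].[O-]S(=O)c1ccccn1
Why: Acid-mediated condensation of a lactol with a sulfinic acid through the cyclic oxocarbenium ion should give the anomeric sulfone by S-alkylation, with CaCl2 taking up the water; the anomeric configuration is irrelevant.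

Step 3
Reactants: 4 2-{[(5R)-5-ethenyl-5-methyloxolan-2-yl]sulfonyl}pyridine
Product: 6 (2R)-2-methyl-5-(pyridin-2-ylsulfonyl)oxolane-2-carbaldehyde, via secondary ozonide 5 (not isolated)
Conditions: O3, CH2Cl2, −78 °C; then Me2S, −78 °C → rt
Reagents that add atoms: ozone, [O-][O+]=O
Why: Ozonolysis of the only remaining alkene gives the non-enolisable α-alkoxy aldehyde (C5), the electron-poor sulfonylpyridine being inert to ozone at −78 °C.

Step 4
Reactants: 7 but-2-yne-1,4-diol
Product: 8 4-[(tert-butyldimethylsilyl)oxy]but-2-yn-1-ol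
Conditions: TBSCl (1 equiv), imidazole, 7 (3 equiv), DMF, 0 °C → rt
Reagents that add atoms: tert-butyldimethylsilyl chloride, CC(C)(C)[Si](C)(C)Cl
Why: Statistical monosilylation of a symmetrical diol used in excess.

Step 5
Reactants: 8 4-[(tert-butyldimethylsilyl)oxy]but-2-yn-1-ol
Product: 11 3-{[(tert-butyldimethylsilyl)oxy]methyl}-4-ethenylfuran-2(5H)-one, via cyclic alkenylmagnesium alkoxide 9 (not isolated), via hydroxy acid 10 (not isolated)
Conditions: CH2=CHMgCl (3.5 equiv), THF/cyclohexane, reflux; then CO2, 0 °C; then aq. citric acid, rt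
Reagents that add atoms: vinylmagnesium chloride, C=C[Mg]Cl; carbon dioxide, O=C=O
Why: Alkoxide-directed anti-carbomagnesiation of the propargylic alcohol puts vinyl on C7 and magnesium on C11 in a five-membered chelate; carboxylation then places CO2H cis to CH2OH and lactonisation gives the butenolide, three components joined in one operation.

Step 6
Reactants: 11 3-{[(tert-butyldimethylsilyl)oxy]methyl}-4-ethenylfuran-2(5H)-one
Product: 13 4-{[(tert-butyldimethylsilyl)oxy]methyl}-5-oxo-2,5-dihydrofuran-3-carbaldehyde, via secondary ozonide 12 (not isolated)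
Conditions: O3 (Sudan Red 7B end-point), CH2Cl2, −78 °C; then Me2S
Reagents that add atoms: ozone, [O-][O+]=O
Why: Ozonolysis takes the terminal vinyl group in preference to the tetrasubstituted butenolide alkene, which is deactivated by conjugation with the lactone carbonyl.

Step 7
Reactants: 13 4-{[(tert-butyldimethylsilyl)oxy]methyl}-5-oxo-2,5-dihydrofuran-3-carbaldehyde
Product: 15 3-{[(tert-butyldimethylsilyl)oxy]methyl}-4-[(1S)-1-hydroxy-3-methylbut-3-en-1-yl]furan-2(5H)-one, via pinacol borate ester 14 (not isolated)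
Conditions: 2-methylallyl-B(pin) (1.3 equiv), (S)-TRIP phosphoric acid [(S)-3,3′-bis(2,4,6-triisopropylphenyl)-1,1′-binaphthyl-2,2′-diyl hydrogen phosphate, 5 mol %], 4 Å molecular sieves, toluene, −30 °C; aq. NaHCO3
Reagents that add atoms: 2-methylallylboronic acid pinacol ester, CC(=C)CB1OC(C)(C)C(C)(C)O1
Why: Chiral phosphoric acid-catalysed allylboration through a closed chair transition state; the (S)-catalyst is chosen to deliver the methallyl group to the Si face of the aldehyde, which sets C8 as (S), and the methallyl group is a masked methyl ketone.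

Step 8
Reactants: 15 3-{[(tert-butyldimethylsilyl)oxy]methyl}-4-[(1S)-1-hydroxy-3-methylbut-3-en-1-yl]furan-2(5H)-one
Product: 16 4-[(1S)-1-[(tert-butyldimethylsilyl)oxy]-3-methylbut-3-en-1-yl]-3-{[(tert-butyldimethylsilyl)oxy]methyl}furan-2(5H)-one
Conditions: TBSOTf, 2,6-lutidine, CH2Cl2, −78 °C
Reagents that add atoms: tert-butyldimethylsilyl triflate, CC(C)(C)[Si](C)(C)OS(=O)(=O)C(F)(F)F
Why: Silylation of the secondary allylic alcohol with a weak, hindered base that leaves the acidic butenolide γ-protons alone.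

Step 9
Reactants: 16 bis-silyl butenolide; 6 (2R)-2-methyl-5-(pyridin-2-ylsulfonyl)oxolane-2-carbaldehyde
Product: 19 C5-acetoxy aldol adduct (5-{(acetyloxy)[(2R)-2-methyl-5-(pyridin-2-ylsulfonyl)oxolan-2-yl]methyl} derivative of 16), via lithium dienolate 17 (not isolated), via lithium aldolate 18 (not isolated)
Conditions: LiN(iPr)2 (1.05 equiv), THF, −78 °C; then 6, −78 °C; then Ac2O, −78 °C; AcOH quench at −78 °C
Reagents that add atoms: acetic anhydride, CC(=O)OC(C)=O
Why: Vinylogous aldol addition of the aromatic 2-furanolate through its γ-carbon C6 (the α-carbon C11 is blocked) to the non-enolisable aldehyde forms C5–C6, and the aldolate is capped in situ as the acetate; C5 and C6 are not controlled and need not be, since both become sp2 in step 12.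

Step 10
Reactants: 19 C5-acetoxy aldol adduct
Product: 21 methyl ketone (4-[(1S)-1-[(tert-butyldimethylsilyl)oxy]-3-oxobutyl] analogue of 19), via secondary ozonide 20 (not isolated)
Conditions: O3 (Sudan Red 7B end-point), CH2Cl2, −78 °C; then Me2S
Reagents that add atoms: ozone, [O-][O+]=O
Why: Ozonolysis unmasks the C10 methyl ketone from the electron-rich 1,1-disubstituted alkene only now, after all enolate chemistry, while the conjugated butenolide alkene, the sulfone and the esters are left alone.

Step 11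
Reactants: 21 methyl ketone bearing the anomeric 2-pyridyl sulfone
Product: 23 (1S,4R,8S,10R)-5-acetoxy-8,13-bis[(tert-butyldimethylsilyl)oxy]-1,4-epoxy-10-hydroxygermacr-7(11)-en-12,6-olide (C5/C6 mixture), via anomeric organosamarium 22 (not isolated)
Conditions: SmI2 (3 equiv, 0.1 M in THF), slow addition of 21 in THF (final 2 mM), 20 °C; then sat. aq. NH4Cl
Reagents that add atoms: none
Why: SmI2 reduces the 2-pyridyl sulfone by inner-sphere electron transfer through the pyridine nitrogen, sulfinate leaves, and the C1 radical is reduced again to the α-alkoxy organosamarium 22 (trivalent samarium), which adds to the C10 ketone through a four-centre transition state. The closest known reaction is the intermolecular samarium Barbier coupling of anomeric 2-pyridyl sulfones with ketones, run here intramolecularly as in medium-ring SmI2 Barbier cyclisations. The ten-membered carbocycle, and with it the nine-membered oxacycle of the 11-oxabicyclo[6.2.1]undecane, closes by 10-exo-trig 1,2-addition to the carbonyl. C1 is controlled by the C4 quaternary centre: the sulfone epimers converge on one planar radical, and only the C1–C10 bond cis to the C4–C5 bond across the oxolane can span the tether, which gives (1S). C10 is controlled by chelation: samarium held by C1 and the ring oxygen delivers the carbonyl oxygen gauche to the ring oxygen while C9 has to point back along the tether, so the methyl group ends anti to the ring oxygen, which is (10R). The step needs reduction of the sulfone in preference to the ketone and the butenolide (secured by the pyridyl group and by the absence of HMPA or protic additives) and ring closure ahead of protonation of 22 (secured by capping every hydroxyl and by slow addition of 21 to excess SmI2).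

Step 12
Reactants: 23 macrocyclic C5-acetate
Product: 25 (1S,4R,5E,8S,10R)-1,4-epoxy-8,10,13-trihydroxygermacra-5,7(11)-dien-12,6-olide, via ylidene bis-silyl ether 24 (not isolated)
Conditions: DBU (2 equiv), THF, 0 °C → rt; then HF·pyridine, pyridine, 0 °C → rt
Reagents that add atoms: none
Why: E1cB elimination: DBU removes the acidic γ-proton at C6 and the furanolate expels the C5 acetate, so all C5/C6 diastereomers converge on the C5=C6 enol lactone whose ring-cis (5E) geometry is imposed by the bicyclic frame; HF·pyridine then cleaves both silyl ethers under acidic conditions that spare the enol lactone.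

Step 13
Reactants: 25 8,10,13-triol
Product: 26 (1S,4R,5E,8S,10R)-13-acetoxy-1,4-epoxy-8,10-dihydroxygermacra-5,7(11)-dien-12,6-olide
Conditions: AcCl (1.1 equiv), 2,4,6-collidine, CH2Cl2, −78 °C
Reagents that add atoms: acetyl chloride, CC(=O)Cl
Why: Kinetically selective acylation of the primary allylic C13 hydroxyl over the hindered secondary C8 and tertiary C10 hydroxyls.

Step 14
Reactants: 26 13-acetate
Product: 27 target CNP0516045.1
Conditions: methacrylic anhydride, Et3N, DMAP (cat.), CH2Cl2, 0 °C → rt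
Reagents that add atoms: methacrylic anhydride, CC(=C)C(=O)OC(=O)C(C)=C
Why: DMAP-catalysed esterification (Steglich-type acyl transfer) of the secondary C8 hydroxyl; the tertiary C10 hydroxyl is too hindered to react.

Compound list
1 | (R)-(−)-linalool, (3R)-3,7-dimethylocta-1,6-dien-3-ol | C=C[C@](C)(O)CCC=C(C)C | starting material
2 | secondary ozonide of 1, (3R)-5-(5,5-dimethyl-1,2,4-trioxolan-3-yl)-3-methylpent-1-en-3-ol | C=C[C@](C)(O)CCC1OOC(C)(C)O1 | intermediate (not isolated)
3 | (5R)-5-ethenyl-5-methyloxolan-2-ol | C=C[C@@]1(C)CCC(O)O1 | intermediate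
4 | 2-{[(5R)-5-ethenyl-5-methyloxolan-2-yl]sulfonyl}pyridine | C=C[C@@]1(C)CCC(S(=O)(=O)c2ccccn2)O1 | intermediate
5 | secondary ozonide of 4, 2-{[(5R)-5-methyl-5-(1,2,4-trioxolan-3-yl)oxolan-2-yl]sulfonyl}pyridine | C1(OCOO1)[C@@]2(C)CCC(S(=O)(=O)c3ccccn3)O2 | intermediate (not isolated)
6 | (2R)-2-methyl-5-(pyridin-2-ylsulfonyl)oxolane-2-carbaldehyde | O=C[C@@]1(C)CCC(S(=O)(=O)c2ccccn2)O1 | intermediate
7 | but-2-yne-1,4-diol | OCC#CCO | starting material
8 | 4-[(tert-butyldimethylsilyl)oxy]but-2-yn-1-ol | CC(C)(C)[Si](C)(C)OCC#CCO | intermediate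
9 | cyclic alkenylmagnesium alkoxide (five-membered chelate; vinyl on C7, magnesium on C11) | C=CC1=C(CO[Si](C)(C)C(C)(C)C)[Mg]OC1 | intermediate (not isolated)
10 | (2Z)-2-{[(tert-butyldimethylsilyl)oxy]methyl}-3-(hydroxymethyl)penta-2,4-dienoic acid | OC/C(C=C)=C(/CO[Si](C)(C)C(C)(C)C)C(=O)O | intermediate (not isolated)
11 | 3-{[(tert-butyldimethylsilyl)oxy]methyl}-4-ethenylfuran-2(5H)-one | C=CC1=C(CO[Si](C)(C)C(C)(C)C)C(=O)OC1 | intermediate
12 | secondary ozonide of 11, 3-{[(tert-butyldimethylsilyl)oxy]methyl}-4-(1,2,4-trioxolan-3-yl)furan-2(5H)-one | C1(OCOO1)C2=C(CO[Si](C)(C)C(C)(C)C)C(=O)OC2 | intermediate (not isolated)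
13 | 4-{[(tert-butyldimethylsilyl)oxy]methyl}-5-oxo-2,5-dihydrofuran-3-carbaldehyde | O=CC1=C(CO[Si](C)(C)C(C)(C)C)C(=O)OC1 | intermediate
14 | pinacol borate ester of 15 | CC(=C)C[C@H](OB1OC(C)(C)C(C)(C)O1)C2=C(CO[Si](C)(C)C(C)(C)C)C(=O)OC2 | intermediate (not isolated)
15 | 3-{[(tert-butyldimethylsilyl)oxy]methyl}-4-[(1S)-1-hydroxy-3-methylbut-3-en-1-yl]furan-2(5H)-one | CC(=C)C[C@H](O)C1=C(CO[Si](C)(C)C(C)(C)C)C(=O)OC1 | intermediate
16 | 4-[(1S)-1-[(tert-butyldimethylsilyl)oxy]-3-methylbut-3-en-1-yl]-3-{[(tert-butyldimethylsilyl)oxy]methyl}furan-2(5H)-one | CC(=C)C[C@H](O[Si](C)(C)C(C)(C)C)C1=C(CO[Si](C)(C)C(C)(C)C)C(=O)OC1 | intermediate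
17 | lithium 2-furanolate (dienolate) of 16 | CC(=C)C[C@H](O[Si](C)(C)C(C)(C)C)c1coc(O[Li])c1CO[Si](C)(C)C(C)(C)C | intermediate (not isolated)
18 | lithium aldolate from 17 and 6 | CC(=C)C[C@H](O[Si](C)(C)C(C)(C)C)C1=C(CO[Si](C)(C)C(C)(C)C)C(=O)OC1C(O[Li])[C@@]1(C)CCC(S(=O)(=O)c2ccccn2)O1 | intermediate (not isolated)
19 | 5-{(acetyloxy)[(2R)-2-methyl-5-(pyridin-2-ylsulfonyl)oxolan-2-yl]methyl}-4-[(1S)-1-[(tert-butyldimethylsilyl)oxy]-3-methylbut-3-en-1-yl]-3-{[(tert-butyldimethylsilyl)oxy]methyl}furan-2(5H)-one | CC(=C)C[C@H](O[Si](C)(C)C(C)(C)C)C1=C(CO[Si](C)(C)C(C)(C)C)C(=O)OC1C(OC(C)=O)[C@@]1(C)CCC(S(=O)(=O)c2ccccn2)O1 | intermediate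
20 | secondary ozonide of 19 (3-methyl-1,2,4-trioxolan-3-yl in place of the isopropenyl group) | CC1(OCOO1)C[C@H](O[Si](C)(C)C(C)(C)C)C2=C(CO[Si](C)(C)C(C)(C)C)C(=O)OC2C(OC(C)=O)[C@@]3(C)CCC(S(=O)(=O)c4ccccn4)O3 | intermediate (not isolated)
21 | 5-{(acetyloxy)[(2R)-2-methyl-5-(pyridin-2-ylsulfonyl)oxolan-2-yl]methyl}-4-[(1S)-1-[(tert-butyldimethylsilyl)oxy]-3-oxobutyl]-3-{[(tert-butyldimethylsilyl)oxy]methyl}furan-2(5H)-one | CC(=O)C[C@H](O[Si](C)(C)C(C)(C)C)C1=C(CO[Si](C)(C)C(C)(C)C)C(=O)OC1C(OC(C)=O)[C@@]1(C)CCC(S(=O)(=O)c2ccccn2)O1 | intermediate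
22 | anomeric diiodosamarium species (SmI2 group on C1 in place of the sulfonyl group of 21) | CC(=O)C[C@H](O[Si](C)(C)C(C)(C)C)C1=C(CO[Si](C)(C)C(C)(C)C)C(=O)OC1C(OC(C)=O)[C@@]1(C)CCC([Sm](I)I)O1 | intermediate (not isolated)
23 | (1S,4R,8S,10R)-5-acetoxy-8,13-bis[(tert-butyldimethylsilyl)oxy]-1,4-epoxy-10-hydroxygermacr-7(11)-en-12,6-olide | CC(C)(C)[Si](C)(C)O[C@H]1C[C@@](C)(O)[C@@H]2CC[C@](C)(C(OC(C)=O)C3OC(=O)C(CO[Si](C)(C)C(C)(C)C)=C31)O2 | intermediate
24 | (1S,4R,5E,8S,10R)-8,13-bis[(tert-butyldimethylsilyl)oxy]-1,4-epoxy-10-hydroxygermacra-5,7(11)-dien-12,6-olide | CC(C)(C)[Si](C)(C)O[C@H]1C[C@@](C)(O)[C@@H]2CC[C@](C)(/C=C3/OC(=O)C(CO[Si](C)(C)C(C)(C)C)=C31)O2 | intermediate (not isolated)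
25 | (1S,4R,5E,8S,10R)-1,4-epoxy-8,10,13-trihydroxygermacra-5,7(11)-dien-12,6-olide | O[C@H]1C[C@@](C)(O)[C@@H]2CC[C@](C)(/C=C3/OC(=O)C(CO)=C31)O2 | intermediate
26 | (1S,4R,5E,8S,10R)-13-acetoxy-1,4-epoxy-8,10-dihydroxygermacra-5,7(11)-dien-12,6-olide | O[C@H]1C[C@@](C)(O)[C@@H]2CC[C@](C)(/C=C3/OC(=O)C(COC(C)=O)=C31)O2 | intermediate
27 | CNP0516045.1, (1S,4R,5E,8S,10R)-13-acetoxy-1,4-epoxy-10-hydroxy-8-(2-methylprop-2-enoyloxy)germacra-5,7(11)-dien-12,6-olide | C=C(C)C(=O)O[C@H]1C[C@@](C)(O)[C@@H]2CC[C@](C)(/C=C3/OC(=O)C(COC(C)=O)=C31)O2 | target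

Total step count: 14.
Longest linear sequence: 11 steps (steps 4–14, from but-2-yne-1,4-diol); the linalool branch (steps 1–3) joins at step 9.

Steps most likely to fail

1. Step 11 (key cyclisation). Several processes may compete with ring closure onto the hindered methyl ketone:
- protonation of the anomeric organosamarium before it reaches the ketone;
- 6-exo addition of the C1 radical to the butenolide;
- over-reduction of the butenolide by excess SmI2;
- attack on the wrong face of the ketone.

Fallback: C10 is built in two stages, closing the same bond onto a more reactive aldehyde and adding the methyl group afterwards. It sets out from 13. (S)-TRIP-catalysed allylboration with allylboronic acid pinacol ester gives 3-{[(tert-butyldimethylsilyl)oxy]methyl}-4-[(1S)-1-hydroxybut-3-en-1-yl]furan-2(5H)-one F1. Silylation with TBSOTf/2,6-lutidine gives the bis-silyl ether F2. The furanolate aldol with 6 and acetate capping, as in step 9, gives the allyl analogue of 19, F3. Ozonolysis gives the β-silyloxy aldehyde F4. SmI2 under the conditions of step 11 closes C1–C10 onto the aldehyde to give the macrocyclic secondary alcohol F5 (C10 epimers). Dess–Martin oxidation gives the macrocyclic C10 ketone F6. Chelation-controlled addition of MeTiCl3 (CH2Cl2, −78 °C), in which titanium bridges the ketone and oxolane oxygens and methyl enters anti to C2, should give (10R) and comes back to the route at 23.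

2. Step 9 (fragment union). The anomeric sulfinate may be lost by base-induced elimination to the dihydrofuran during the aldol. The C5 acetate may also be lost prematurely by E1cB, which would give the open-chain ylidene of the wrong geometry.

Fallback: the sulfone is introduced only after the union. It sets out from 3. MeOH with pyridinium p-toluenesulfonate gives the methyl acetal (5R)-5-ethenyl-2-methoxy-5-methyloxolane F7. Ozonolysis gives (2R)-5-methoxy-2-methyloxolane-2-carbaldehyde F8. The furanolate aldol of 16 with F8 and acetate capping gives the methyl-acetal analogue of 19, F9. Ozonolysis gives the methyl-acetal analogue of 21, F10. Acetal exchange with sodium pyridine-2-sulfinate/CF3CO2H/CaCl2 in CH2Cl2 then installs the sulfone directly before use and comes back to the route at 21.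

3. Step 2 (direct sulfination). Pyridine-2-sulfinic acid may disproportionate or desulfinate before it captures the oxocarbenium ion, and the tertiary allylic C4–O bond may ionise under the acid.

Fallback: a substitution–oxidation sequence. It sets out from 3. 2-Mercaptopyridine with catalytic pyridinium p-toluenesulfonate (CH2Cl2, 4 Å molecular sieves) gives the thioacetal 2-{[(5R)-5-ethenyl-5-methyloxolan-2-yl]sulfanyl}pyridine F11. Oxidation with mCPBA/NaHCO3 (CH2Cl2, 0 °C), which is faster at sulfur than at the vinyl group, comes back to the route at 4.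

Further compounds
F1 | step 11 | 3-{[(tert-butyldimethylsilyl)oxy]methyl}-4-[(1S)-1-hydroxybut-3-en-1-yl]furan-2(5H)-one | C=CC[C@H](O)C1=C(CO[Si](C)(C)C(C)(C)C)C(=O)OC1
F2 | step 11 | 4-[(1S)-1-[(tert-butyldimethylsilyl)oxy]but-3-en-1-yl]-3-{[(tert-butyldimethylsilyl)oxy]methyl}furan-2(5H)-one | C=CC[C@H](O[Si](C)(C)C(C)(C)C)C1=C(CO[Si](C)(C)C(C)(C)C)C(=O)OC1
F3 | step 11 | allyl analogue of 19 (but-3-en-1-yl side chain) | C=CC[C@H](O[Si](C)(C)C(C)(C)C)C1=C(CO[Si](C)(C)C(C)(C)C)C(=O)OC1C(OC(C)=O)[C@@]1(C)CCC(S(=O)(=O)c2ccccn2)O1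
F4 | step 11 | aldehyde analogue of 21 (3-oxopropyl side chain) | O=CC[C@H](O[Si](C)(C)C(C)(C)C)C1=C(CO[Si](C)(C)C(C)(C)C)C(=O)OC1C(OC(C)=O)[C@@]1(C)CCC(S(=O)(=O)c2ccccn2)O1
F5 | step 11 | (1S,4R,8S)-5-acetoxy-8,13-bis[(tert-butyldimethylsilyl)oxy]-1,4-epoxy-10-hydroxy-14-norgermacr-7(11)-en-12,6-olide | CC(C)(C)[Si](C)(C)O[C@H]1CC(O)[C@@H]2CC[C@](C)(C(OC(C)=O)C3OC(=O)C(CO[Si](C)(C)C(C)(C)C)=C31)O2
F6 | step 11 | (1S,4R,8S)-5-acetoxy-8,13-bis[(tert-butyldimethylsilyl)oxy]-1,4-epoxy-10-oxo-14-norgermacr-7(11)-en-12,6-olide | CC(C)(C)[Si](C)(C)O[C@H]1CC(=O)[C@@H]2CC[C@](C)(C(OC(C)=O)C3OC(=O)C(CO[Si](C)(C)C(C)(C)C)=C31)O2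
F7 | step 9 | (5R)-5-ethenyl-2-methoxy-5-methyloxolane | C=C[C@@]1(C)CCC(OC)O1
F8 | step 9 | (2R)-5-methoxy-2-methyloxolane-2-carbaldehyde | O=C[C@@]1(C)CCC(OC)O1
F9 | step 9 | methyl-acetal analogue of 19 (5-methoxy in place of the pyridin-2-ylsulfonyl group) | CC(=C)C[C@H](O[Si](C)(C)C(C)(C)C)C1=C(CO[Si](C)(C)C(C)(C)C)C(=O)OC1C(OC(C)=O)[C@@]1(C)CCC(OC)O1
F10 | step 9 | methyl-acetal analogue of 21 (5-methoxy in place of the pyridin-2-ylsulfonyl group) | CC(=O)C[C@H](O[Si](C)(C)C(C)(C)C)C1=C(CO[Si](C)(C)C(C)(C)C)C(=O)OC1C(OC(C)=O)[C@@]1(C)CCC(OC)O1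
F11 | step 2 | 2-{[(5R)-5-ethenyl-5-methyloxolan-2-yl]sulfanyl}pyridine | C=C[C@@]1(C)CCC(Sc2ccccn2)O1
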